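**Retrosynthetic overview**

1. The strategy rests on the benzene ring: O at C1 and C4 (para), the side-chain CH2 at C2 (ortho to the C1 oxygen) and CH3 at C5 (para to the chain). This is the pattern an alkenylcarbene/terminal alkyne/CO benzannulation delivers, so the arene is made last from alkyne 31 and carbene complex 35. The 4-methoxyphenol is then taken to the hydroquinone through the quinone.
2. Alkyne 31: the C2′ and C3′ oxygens come from Sharpless epoxidation of the 2-substituted allylic alcohol 28, followed by acetate opening at C3′ with inversion and acetylation.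
3. Ketal 27: the C1–C2′ bond is formed by adding alkenyllithium 24 (built from but-2-yne-1,4-diol, with the propargyl unit already attached) to γ-lactone 15. Acid then closes the 2,8-dioxabicyclo[3.2.1]octane.
4. Lactone 15: C5 comes from (R)-linalool via lavender lactone; C3 is set by Nozaki–Hiyama–Kishi coupling with (E)-alkenyl iodide 11, oxidation and CBS reduction.
5. Ring order: oxolanone ring, then the bridged ketal (oxolane, 1,3-dioxane and oxepane rings closed in one operation), then the benzene ring.

Key step: step 22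

Remark: (R)-(−)-linalool of high enantiomeric purity is assumed to be commercial. Locants used below: ketal C1, O2, C3, C4, C5, C6, C7, O8; acyclic unit C1′ (CH2O), C2′ (tertiary carbinol), C3′ (CHO), C4′ (propargylic, later benzylic CH2).

**Route**

Step 1
Reactants: 1 (R)-linalool
Product: 2 (5R)-5-ethenyl-5-methyloxolan-2-ol (lactol, both anomers)
Conditions: O3 (1.0 equiv, Sudan III end-point), CH2Cl2/MeOH, −78 °C; then Me2S, −78 °C to rt
Reagents that add atoms: ozone, [O-][O+]=O
Why: Ozonolysis with reductive work-up should cleave the electron-rich trisubstituted alkene much faster than the vinyl group, and the 4-hydroxy aldehyde closes to the five-membered lactol without touching the carbinol centre.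

Step 2
Reactants: 2 (5R)-5-ethenyl-5-methyloxolan-2-ol
Product: 3 (5R)-5-ethenyl-5-methyloxolan-2-one ((R)-lavender lactone)
Conditions: TEMPO (10 mol%), PhI(OAc)2, CH2Cl2, rt
Reagents that add atoms: none
Why: Oxoammonium (TEMPO) oxidation of a lactol to the lactone is mild and leaves the vinyl group alone.

Step 3
Reactants: 3 (R)-lavender lactone
Product: 5 (5R)-5-(2-hydroxyethyl)-5-methyloxolan-2-one, via B-alkyl-9-BBN adduct 4 (not isolated)
Conditions: 9-BBN, THF, 0 °C to rt; then NaBO3·4H2O, H2O, rt
Reagents that add atoms: sodium perborate, [Na+].[O-]OB=O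
Why: Hydroboration–oxidation with 9-BBN should place boron on the terminal carbon of the vinyl group next to the quaternary centre, lactones being reduced only slowly by this borane, and perborate oxidises the C–B bond under mild conditions.

Step 4
Reactants: 5 (5R)-5-(2-hydroxyethyl)-5-methyloxolan-2-one
Product: 6 2-[(2R)-2-methyl-5-oxooxolan-2-yl]acetaldehyde
Conditions: Dess–Martin periodinane, NaHCO3, CH2Cl2, 0 °C to rt; used crude
Reagents that add atoms: none
Why: Buffered Dess–Martin oxidation is neutral enough to avoid β-elimination of the tertiary acyloxy group from the aldehyde.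

Step 5
Reactants: 7 6-methylhept-5-en-2-one
Product: 9 6-methylhept-5-en-1-yne, via enol diethyl phosphate 8 (not isolated)
Conditions: LDA, THF, −78 °C; ClP(O)(OEt)2; then LDA (2.2 equiv), −78 °C to rt
Reagents that add atoms: none
Why: Kinetic enolisation at the methyl group, O-phosphorylation and base-induced elimination of the enol phosphate is the standard methyl ketone to terminal alkyne conversion.

Step 6
Reactants: 9 6-methylhept-5-en-1-yne
Product: 11 (1E)-1-iodo-2,6-dimethylhepta-1,5-diene, via alkenyldimethylalane 10 (not isolated)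
Conditions: Me3Al, Cp2ZrCl2 (cat.), CH2Cl2, rt; then I2, THF, −30 °C
Reagents that add atoms: trimethylaluminium, C[Al](C)C; iodine, II
Why: Negishi zirconium-catalysed carboalumination adds methyl and aluminium syn across the alkyne, and iodinolysis with retention gives the E trisubstituted alkenyl iodide.

Step 7
Reactants: 6 2-[(2R)-2-methyl-5-oxooxolan-2-yl]acetaldehyde; 11 (1E)-1-iodo-2,6-dimethylhepta-1,5-diene
Product: 12 (5R)-5-[(3E)-2-hydroxy-4,8-dimethylnona-3,7-dien-1-yl]-5-methyloxolan-2-one (both carbinol epimers)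
Conditions: CrCl2, NiCl2 (cat.), DMSO, rt
Reagents that add atoms: none
Why: Nozaki–Hiyama–Kishi coupling adds the alkenylchromium to the aldehyde only, under non-basic conditions and with retention of alkene geometry; the carbinol configuration is not controlled because the next step removes it.

Step 8
Reactants: 12 allylic alcohol (epimer mixture)
Product: 13 (5R)-5-[(3E)-4,8-dimethyl-2-oxonona-3,7-dien-1-yl]-5-methyloxolan-2-one
Conditions: Dess–Martin periodinane, NaHCO3, CH2Cl2, 0 °C
Reagents that add atoms: none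
Why: Dess–Martin oxidation of the allylic alcohol converges both epimers on one enone without base that could trigger β-elimination of the lactone oxygen.

Step 9
Reactants: 13 enone
Product: 14 (5R)-5-[(2S,3E)-2-hydroxy-4,8-dimethylnona-3,7-dien-1-yl]-5-methyloxolan-2-one
Conditions: (R)-2-methyl-CBS-oxazaborolidine (0.5 equiv), catecholborane, toluene, −78 °C
Reagents that add atoms: none
Why: Corey–Bakshi–Shibata reduction; the alkenyl group acts as the large substituent, so the (R)-catalyst should deliver hydride to the face that gives the (S)-allylic alcohol (future C3), with 1,2-selectivity and no reduction of the lactone.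

Step 10
Reactants: 14 (S)-allylic alcohol
Product: 15 (5R)-5-{(2S,3E)-4,8-dimethyl-2-[(triethylsilyl)oxy]nona-3,7-dien-1-yl}-5-methyloxolan-2-one
Conditions: TESCl, imidazole, CH2Cl2, 0 °C
Reagents that add atoms: chlorotriethylsilane, CC[Si](Cl)(CC)CC
Why: Silylation masks the hydroxyl for the organolithium step with a group that the later acid step removes in the same flask.

Step 11
Reactants: 16 but-2-yne-1,4-diol
Product: 17 4-[(tert-butyldimethylsilyl)oxy]but-2-yn-1-ol
Conditions: NaH (1.0 equiv), THF, rt; then TBSCl (1.0 equiv)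
Reagents that add atoms: tert-butyldimethylsilyl chloride, CC(C)(C)[Si](C)(C)Cl
Why: Monosilylation of a symmetrical diol through its sparingly soluble monosodium alkoxide is a standard desymmetrisation.

Step 12
Reactants: 17 4-[(tert-butyldimethylsilyl)oxy]but-2-yn-1-ol
Product: 19 (2Z)-4-[(tert-butyldimethylsilyl)oxy]-3-iodobut-2-en-1-ol, via cyclic alkenylalanate 18 (not isolated)
Conditions: Red-Al, THF, 0 °C to rt; EtOAc; then I2, THF, −78 °C
Reagents that add atoms: iodine, II
Why: Hydroxyl-directed trans-hydroalumination places aluminium on the alkyne carbon distal to the free hydroxyl and cis to its CH2, and iodinolysis with retention gives the Z iodide with the two CH2O groups trans.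

Step 13
Reactants: 19 (2Z)-4-[(tert-butyldimethylsilyl)oxy]-3-iodobut-2-en-1-ol
Product: 20 {[(2Z)-4-bromo-2-iodobut-2-en-1-yl]oxy}(tert-butyl)dimethylsilane
Conditions: CBr4, PPh3, CH2Cl2, 0 °C
Reagents that add atoms: carbon tetrabromide, BrC(Br)(Br)Br
Why: Appel bromination of the primary allylic alcohol proceeds by SN2 at the oxyphosphonium, leaving the vinyl iodide, the silyl ether and the alkene geometry intact.

Step 14
Reactants: 20 allylic bromide; 21 ethynyltrimethylsilane
Product: 23 tert-butyl{[(2Z)-2-iodo-6-(trimethylsilyl)hex-2-en-5-yn-1-yl]oxy}dimethylsilane, via alkynylmagnesium bromide 22 (not isolated)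
Conditions: 21, EtMgBr, THF, 0 °C to rt; then CuBr·SMe2 (10 mol%), 20, 0 °C to rt
Reagents that add atoms: none
Why: Copper-catalysed coupling of an alkynyl Grignard reagent with a primary allylic bromide gives the skipped enyne by direct substitution; attack at the iodine-bearing, fully substituted carbon is disfavoured, and the vinyl iodide does not react without palladium.

Step 15
Reactants: 23 enyne vinyl iodide (1.3 equiv); 15 TES-protected lactone
Product: 25 γ-hydroxy enone with C2′=C3′ Z (open form, in equilibrium with its five-membered hemiketal; used crude), via alkenyllithium 24 (not isolated)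
Conditions: 23, t-BuLi (2.6 equiv), Et2O, −78 °C; then 15 in THF, −78 °C; AcOH quench at −78 °C
Reagents that add atoms: none
Why: Iodine–lithium exchange retains the alkene geometry, and a single addition of the alkenyllithium to the γ-lactone should hold at the tetrahedral lithium lactolate until the cold quench, which forms the C1–C2′ bond.

Step 16
Reactants: 25 γ-hydroxy enone
Product: 27 tert-butyl({(2Z)-2-[(1R,3S,5R)-3-[(1E)-2,6-dimethylhepta-1,5-dien-1-yl]-5-methyl-2,8-dioxabicyclo[3.2.1]octan-1-yl]-6-(trimethylsilyl)hex-2-en-5-yn-1-yl}oxy)dimethylsilane, via desilylated dihydroxy enone 26 (not isolated)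
Conditions: PPTS, MeOH, rt; then CSA (5 mol%), CH2Cl2, 4 Å MS, 0 °C
Reagents that add atoms: none
Why: Methanolysis of the TES ether frees the C3 hydroxyl, and acid-catalysed intramolecular ketalisation of the ketone with the tertiary and secondary hydroxyls closes the bridged ketal; the C1 configuration is dictated by the C5 centre through the bridge, and the C3 alkenyl group sits equatorial on the dioxane chair.

Step 17
Reactants: 27 silylated bicyclic ketal
Product: 28 (2Z)-2-[(1R,3S,5R)-3-[(1E)-2,6-dimethylhepta-1,5-dien-1-yl]-5-methyl-2,8-dioxabicyclo[3.2.1]octan-1-yl]hex-2-en-5-yn-1-ol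
Conditions: TBAF (3 equiv), THF, 0 °C
Reagents that add atoms: none
Why: Fluoride cleaves the O–TBS and the alkynyl C–TMS bonds in one operation, giving the allylic alcohol and the terminal alkyne.

Step 18
Reactants: 28 allylic alcohol
Product: 29 {(2S,3S)-2-[(1R,3S,5R)-3-[(1E)-2,6-dimethylhepta-1,5-dien-1-yl]-5-methyl-2,8-dioxabicyclo[3.2.1]octan-1-yl]-3-(prop-2-yn-1-yl)oxiran-2-yl}methanol
Conditions: Ti(OiPr)4 (20 mol%), L-(+)-diethyl tartrate (24 mol%), t-BuOOH, 4 Å MS, CH2Cl2, −20 °C
Reagents that add atoms: tert-butyl hydroperoxide, CC(C)(C)OO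
Why: Sharpless asymmetric epoxidation oxidises only the alkene of the allylic alcohol among the three alkenes; the bulky ketal sits at the tolerant C2 position, and the L-(+)-tartrate catalyst should deliver oxygen to the face that gives the (2S,3S)-epoxide, which sets C2′.

Step 19
Reactants: 29 epoxy alcohol
Product: 30 (2S,3R)-1,2-dihydroxy-2-[(1R,3S,5R)-3-[(1E)-2,6-dimethylhepta-1,5-dien-1-yl]-5-methyl-2,8-dioxabicyclo[3.2.1]octan-1-yl]hex-5-yn-3-yl acetate
Conditions: Ti(OiPr)4 (1.5 equiv), AcOH (3 equiv), CH2Cl2, rt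
Reagents that add atoms: acetic acid, CC(O)=O
Why: Titanium-mediated opening of a 2,3-epoxy alcohol by a carboxylic acid is selective for the carbon distal to the CH2OH group, so acetate should attack C3′ by SN2 with inversion and give the 3′R centre while the quaternary C2′ keeps its oxygen; any 1,3-acetyl shift to C1′ is harmless because step 20 converges both on the diacetate.

Step 20
Reactants: 30 monoacetate
Product: 31 (2S,3R)-2-hydroxy-2-[(1R,3S,5R)-3-[(1E)-2,6-dimethylhepta-1,5-dien-1-yl]-5-methyl-2,8-dioxabicyclo[3.2.1]octan-1-yl]hex-5-yne-1,3-diyl diacetate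
Conditions: Ac2O, pyridine, DMAP (cat.), CH2Cl2, 0 °C
Reagents that add atoms: acetic anhydride, CC(=O)OC(C)=O
Why: Acylation of the primary hydroxyl is fast, while the tertiary hydroxyl flanked by two fully substituted carbons should stay free at 0 °C.

Step 21
Reactants: 32 2-bromopropene
Product: 35 pentacarbonyl[methoxy(prop-1-en-2-yl)carbene]chromium, via isopropenyllithium 33 (not isolated), via lithium acylchromate 34 (not isolated)
Conditions: t-BuLi (2 equiv), Et2O, −78 °C; Cr(CO)6, 0 °C to rt; then Me3OBF4, CH2Cl2/H2O, 0 °C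
Reagents that add atoms: chromium hexacarbonyl, O=C=[Cr](=C=O)(=C=O)(=C=O)(=C=O)=C=O; trimethyloxonium tetrafluoroborate, C[O+](C)C.F[B-](F)(F)F
Why: Fischer carbene synthesis: the alkenyllithium adds to a carbonyl ligand and O-methylation of the acylmetalate gives the alkoxy(alkenyl)carbene complex.

Step 22
Reactants: 31 terminal alkyne diacetate; 35 carbene complex (1.5 equiv)
Product: 37 (2S,3R)-2-hydroxy-4-(2-hydroxy-5-methoxy-4-methylphenyl)-2-[(1R,3S,5R)-3-[(1E)-2,6-dimethylhepta-1,5-dien-1-yl]-5-methyl-2,8-dioxabicyclo[3.2.1]octan-1-yl]butane-1,3-diyl diacetate, via tricarbonylchromium arene complex 36 (not isolated)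
Conditions: THF (0.05 M, degassed), 50 °C; then air, EtOAc, rt
Reagents that add atoms: none
Why: This is a Dötz benzannulation of an alkenyl(alkoxy)carbene chromium complex with a terminal alkyne, the closest known reaction type. Thermal loss of one CO lets alkyne 31 coordinate and insert into the Cr=C bond so that its CH carbon bonds to the carbene carbon and its substituted carbon lies distal; CO insertion then gives an η4-vinylketene whose ketene carbon is bonded to that substituted carbon. The benzene ring is closed by 6π-electrocyclisation of this dienylketene (ketene carbon to the isopropenyl CH2), and tautomerisation gives the 4-methoxyphenol as its Cr(CO)3 complex 36, which air frees from the metal. No stereocentre is formed, and the existing ones are remote from the reacting alkyne under neutral conditions. The step needs regioselective insertion, which the steric difference between H and the CH2 chain on the alkyne should secure, placing the chain ortho to the new hydroxyl and para to the methyl; it also needs ring closure to outrun capture of the ketene by the C2′ hydroxyl, which the hindered tertiary position of that hydroxyl and the fast closure of alkenyl-derived ketenes should ensure.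

Step 23
Reactants: 37 4-methoxyphenol
Product: 38 (2S,3R)-2-hydroxy-4-(4-methyl-3,6-dioxocyclohexa-1,4-dien-1-yl)-2-[(1R,3S,5R)-3-[(1E)-2,6-dimethylhepta-1,5-dien-1-yl]-5-methyl-2,8-dioxabicyclo[3.2.1]octan-1-yl]butane-1,3-diyl diacetate
Conditions: (NH4)2Ce(NO3)6 (2.5 equiv), MeCN/H2O, 0 °C, short reaction time
Reagents that add atoms: water, O
Why: Ceric ammonium nitrate oxidation of a 4-methoxyphenol gives the p-quinone by two-electron oxidation, addition of water at the methoxy-bearing carbon and loss of methanol; brief exposure at 0 °C should spare the isolated alkenes, the acetates and the bridged ketal.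

Step 24
Reactants: 38 quinone
Product: 39 (2S,3R)-4-(2,5-dihydroxy-4-methylphenyl)-2-hydroxy-2-[(1R,3S,5R)-3-[(1E)-2,6-dimethylhepta-1,5-dien-1-yl]-5-methyl-2,8-dioxabicyclo[3.2.1]octan-1-yl]butane-1,3-diyl diacetate (target)
Conditions: Na2S2O4, H2O/EtOAc, rt, under argon
Reagents that add atoms: none
Why: Dithionite reduction of a p-benzoquinone to the hydroquinone is fast and neutral and touches no other group.

**Compound list**

1 | (R)-linalool | C=C[C@](C)(O)CCC=C(C)C | starting material
2 | (5R)-5-ethenyl-5-methyloxolan-2-ol | C=C[C@](C)(O1)CCC1O | intermediate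
3 | (5R)-5-ethenyl-5-methyloxolan-2-one | C=C[C@](C)(O1)CCC1=O | intermediate
4 | B-alkyl-9-BBN adduct of 3 (boron on the terminal carbon) | C[C@]1(CCB2C3CCCC2CCC3)CCC(=O)O1 | intermediate
5 | (5R)-5-(2-hydroxyethyl)-5-methyloxolan-2-one | OCC[C@](C)(O1)CCC1=O | intermediate
6 | 2-[(2R)-2-methyl-5-oxooxolan-2-yl]acetaldehyde | O=CC[C@](C)(O1)CCC1=O | intermediate
7 | 6-methylhept-5-en-2-one | CC(=O)CCC=C(C)C | starting material
8 | diethyl 6-methylhepta-1,5-dien-2-yl phosphate | C=C(CCC=C(C)C)OP(=O)(OCC)OCC | intermediate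
9 | 6-methylhept-5-en-1-yne | C#CCCC=C(C)C | intermediate
10 | [(1E)-2,6-dimethylhepta-1,5-dien-1-yl]dimethylaluminium | C[Al](C)/C=C(\C)CCC=C(C)C | intermediate
11 | (1E)-1-iodo-2,6-dimethylhepta-1,5-diene | I/C=C(\C)CCC=C(C)C | intermediate
12 | (5R)-5-[(3E)-2-hydroxy-4,8-dimethylnona-3,7-dien-1-yl]-5-methyloxolan-2-one, both carbinol epimers | OC(C[C@](C)(O1)CCC1=O)/C=C(\C)CCC=C(C)C | intermediate
13 | (5R)-5-[(3E)-4,8-dimethyl-2-oxonona-3,7-dien-1-yl]-5-methyloxolan-2-one | O=C(C[C@](C)(O1)CCC1=O)/C=C(\C)CCC=C(C)C | intermediate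
14 | (5R)-5-[(2S,3E)-2-hydroxy-4,8-dimethylnona-3,7-dien-1-yl]-5-methyloxolan-2-one | O=C1CC[C@](C)(C[C@H](O)/C=C(\C)CCC=C(C)C)O1 | intermediate
15 | (5R)-5-{(2S,3E)-4,8-dimethyl-2-[(triethylsilyl)oxy]nona-3,7-dien-1-yl}-5-methyloxolan-2-one | O=C1CC[C@](C)(C[C@H](O[Si](CC)(CC)CC)/C=C(\C)CCC=C(C)C)O1 | intermediate
16 | but-2-yne-1,4-diol | OCC#CCO | starting material
17 | 4-[(tert-butyldimethylsilyl)oxy]but-2-yn-1-ol | OCC#CCO[Si](C)(C)C(C)(C)C | intermediate
18 | sodium cyclic alkenylalanate (five-membered O–Al–C ring, two 2-methoxyethoxy ligands on Al) | [Na+].COCCO[Al-]1(OCCOC)OCC=C1CO[Si](C)(C)C(C)(C)C | intermediate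
19 | (2Z)-4-[(tert-butyldimethylsilyl)oxy]-3-iodobut-2-en-1-ol | OC/C=C(\I)CO[Si](C)(C)C(C)(C)C | intermediate
20 | {[(2Z)-4-bromo-2-iodobut-2-en-1-yl]oxy}(tert-butyl)dimethylsilane | BrC/C=C(\I)CO[Si](C)(C)C(C)(C)C | intermediate
21 | ethynyltrimethylsilane | C#C[Si](C)(C)C | starting material
22 | [(trimethylsilyl)ethynyl]magnesium bromide | C[Si](C)(C)C#C[Mg]Br | intermediate
23 | tert-butyl{[(2Z)-2-iodo-6-(trimethylsilyl)hex-2-en-5-yn-1-yl]oxy}dimethylsilane | C[Si](C)(C)C#CC/C=C(\I)CO[Si](C)(C)C(C)(C)C | intermediate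
24 | alkenyllithium from 23 (lithium in place of iodine, geometry retained) | C[Si](C)(C)C#CC/C=C(\[Li])CO[Si](C)(C)C(C)(C)C | intermediate
25 | γ-hydroxy enone from 24 and 15 (C2′=C3′ Z; tertiary OH free, C3 OTES) | C[Si](C)(C)C#CC/C=C(/CO[Si](C)(C)C(C)(C)C)C(=O)CC[C@@](C)(O)C[C@H](O[Si](CC)(CC)CC)/C=C(\C)CCC=C(C)C | intermediate
26 | dihydroxy enone (25 without the TES group) | C[Si](C)(C)C#CC/C=C(/CO[Si](C)(C)C(C)(C)C)C(=O)CC[C@@](C)(O)C[C@H](O)/C=C(\C)CCC=C(C)C | intermediate
27 | tert-butyl({(2Z)-2-[(1R,3S,5R)-3-[(1E)-2,6-dimethylhepta-1,5-dien-1-yl]-5-methyl-2,8-dioxabicyclo[3.2.1]octan-1-yl]-6-(trimethylsilyl)hex-2-en-5-yn-1-yl}oxy)dimethylsilane | C[Si](C)(C)C#CC/C=C(/CO[Si](C)(C)C(C)(C)C)[C@]12CC[C@](C)(C[C@@H](/C=C(\C)CCC=C(C)C)O1)O2 | intermediate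
28 | (2Z)-2-[(1R,3S,5R)-3-[(1E)-2,6-dimethylhepta-1,5-dien-1-yl]-5-methyl-2,8-dioxabicyclo[3.2.1]octan-1-yl]hex-2-en-5-yn-1-ol | C#CC/C=C(/CO)[C@]12CC[C@](C)(C[C@@H](/C=C(\C)CCC=C(C)C)O1)O2 | intermediate
29 | {(2S,3S)-2-[(1R,3S,5R)-3-[(1E)-2,6-dimethylhepta-1,5-dien-1-yl]-5-methyl-2,8-dioxabicyclo[3.2.1]octan-1-yl]-3-(prop-2-yn-1-yl)oxiran-2-yl}methanol | OC[C@@]1(O[C@H]1CC#C)[C@]23CC[C@](C)(C[C@@H](/C=C(\C)CCC=C(C)C)O2)O3 | intermediate
30 | (2S,3R)-1,2-dihydroxy-2-[(1R,3S,5R)-3-[(1E)-2,6-dimethylhepta-1,5-dien-1-yl]-5-methyl-2,8-dioxabicyclo[3.2.1]octan-1-yl]hex-5-yn-3-yl acetate | OC[C@](O)([C@@H](CC#C)OC(C)=O)[C@]12CC[C@](C)(C[C@@H](/C=C(\C)CCC=C(C)C)O1)O2 | intermediate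
31 | (2S,3R)-2-hydroxy-2-[(1R,3S,5R)-3-[(1E)-2,6-dimethylhepta-1,5-dien-1-yl]-5-methyl-2,8-dioxabicyclo[3.2.1]octan-1-yl]hex-5-yne-1,3-diyl diacetate | CC(=O)OC[C@](O)([C@@H](CC#C)OC(C)=O)[C@]12CC[C@](C)(C[C@@H](/C=C(\C)CCC=C(C)C)O1)O2 | intermediate
32 | 2-bromopropene | CC(Br)=C | starting material
33 | isopropenyllithium | [Li]C(C)=C | intermediate
34 | lithium pentacarbonyl(2-methylacryloyl)chromate | [Li+].[O-]C(=[Cr](=C=O)(=C=O)(=C=O)(=C=O)=C=O)C(C)=C | intermediate
35 | pentacarbonyl[methoxy(prop-1-en-2-yl)carbene]chromium | COC(=[Cr](=C=O)(=C=O)(=C=O)(=C=O)=C=O)C(C)=C | intermediate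
36 | tricarbonylchromium η6-arene complex of 37 (written as arene plus Cr(CO)3 fragment) | CC(=O)OC[C@](O)([C@@H](Cc1cc(OC)c(C)cc1O)OC(C)=O)[C@]12CC[C@](C)(C[C@@H](/C=C(\C)CCC=C(C)C)O1)O2.O=C=[Cr](=C=O)=C=O | intermediate
37 | (2S,3R)-2-hydroxy-4-(2-hydroxy-5-methoxy-4-methylphenyl)-2-[(1R,3S,5R)-3-[(1E)-2,6-dimethylhepta-1,5-dien-1-yl]-5-methyl-2,8-dioxabicyclo[3.2.1]octan-1-yl]butane-1,3-diyl diacetate | CC(=O)OC[C@](O)([C@@H](Cc1cc(OC)c(C)cc1O)OC(C)=O)[C@]12CC[C@](C)(C[C@@H](/C=C(\C)CCC=C(C)C)O1)O2 | intermediate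
38 | (2S,3R)-2-hydroxy-4-(4-methyl-3,6-dioxocyclohexa-1,4-dien-1-yl)-2-[(1R,3S,5R)-3-[(1E)-2,6-dimethylhepta-1,5-dien-1-yl]-5-methyl-2,8-dioxabicyclo[3.2.1]octan-1-yl]butane-1,3-diyl diacetate | CC(=O)OC[C@](O)([C@@H](CC1=CC(=O)C(C)=CC1=O)OC(C)=O)[C@]12CC[C@](C)(C[C@@H](/C=C(\C)CCC=C(C)C)O1)O2 | intermediate
39 | (2S,3R)-4-(2,5-dihydroxy-4-methylphenyl)-2-hydroxy-2-[(1R,3S,5R)-3-[(1E)-2,6-dimethylhepta-1,5-dien-1-yl]-5-methyl-2,8-dioxabicyclo[3.2.1]octan-1-yl]butane-1,3-diyl diacetate | CC(=O)OC[C@](O)([C@@H](Cc1cc(O)c(C)cc1O)OC(C)=O)[C@]12CC[C@](C)(C[C@@H](/C=C(\C)CCC=C(C)C)O1)O2 | target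

**Step count**

Total steps: 24. Longest linear sequence: 17 steps (steps 1–4, 7–10, 15–20, 22–24).

**Steps most likely to fail**

Step 22 (benzannulation). What may go wrong: the free tertiary hydroxyl may intercept the chromium vinylketene, or a chromium vinylidene formed from the terminal alkyne, before the ring closes, so that oxygen heterocycles form in place of the arene. Alkyne insertion may also stall next to the branched acetoxy-bearing chain. The fallback removes the interfering nucleophile from the substrate and joins demetalation with the oxidation. It sets out from 31, which N-(trimethylsilyl)imidazole in CH2Cl2 should convert into the C2′ trimethylsilyl ether F1. Benzannulation of the silyl ether F1 with 35 under the same thermal conditions should give the silylated 4-methoxyphenol F2. Ceric ammonium nitrate in aqueous acetonitrile should then oxidise the phenol F2 to the quinone and hydrolyse the labile silyl ether in the same acidic medium (followed, if needed, by brief citric acid in methanol). The fallback comes back to the route at 38.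

Step 19 (epoxide opening). What may go wrong: acetate delivery at the neopentyl-like C3′ may be slow, isopropoxide may be transferred from titanium instead, or attack may stray to C2′. The fallback drops the metal-templated carboxylate delivery in favour of Brønsted acid-catalysed hydrolysis by water, the smallest nucleophile. It sets out from 29, which dilute HClO4 in THF/H2O at 0 °C should open at C3′ with inversion, positive charge at C2′ being disfavoured by the adjacent ketal carbon, to give the triol F3. Acetylation of the triol F3 with Ac2O and pyridine at 0 °C should acylate the primary and secondary hydroxyls only. The fallback comes back to the route at 31, bypassing 30.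

Step 15 (lactone–alkenyllithium union). What may go wrong: the tetrahedral lactolate may collapse early and take up a second equivalent of the alkenyllithium, or a proton may be transferred from the lactone α-CH2, returning both partners. The fallback replaces the lactone by an acylating agent that gives a stable chelate. It sets out from 15, which MeNH(OMe)·HCl and Me3Al in CH2Cl2 should open to the hydroxy Weinreb amide F4. Silylation of the tertiary hydroxyl with N-(trimethylsilyl)imidazole should give the bis-silyl amide F5. Addition of alkenyllithium 24 to the amide F5 at −78 °C should stop at the chelated adduct and give, after quench, the bis-silylated enone F6. The acid conditions of step 16 should then remove both silyl ethers from the enone F6 (through 26) and close the ketal, so the fallback comes back to the route at 27.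

**Further compounds**

F1 | step 22 | (2S,3R)-2-[(1R,3S,5R)-3-[(1E)-2,6-dimethylhepta-1,5-dien-1-yl]-5-methyl-2,8-dioxabicyclo[3.2.1]octan-1-yl]-2-[(trimethylsilyl)oxy]hex-5-yne-1,3-diyl diacetate | CC(=O)OC[C@](O[Si](C)(C)C)([C@@H](CC#C)OC(C)=O)[C@]12CC[C@](C)(C[C@@H](/C=C(\C)CCC=C(C)C)O1)O2
F2 | step 22 | (2S,3R)-4-(2-hydroxy-5-methoxy-4-methylphenyl)-2-[(1R,3S,5R)-3-[(1E)-2,6-dimethylhepta-1,5-dien-1-yl]-5-methyl-2,8-dioxabicyclo[3.2.1]octan-1-yl]-2-[(trimethylsilyl)oxy]butane-1,3-diyl diacetate | CC(=O)OC[C@](O[Si](C)(C)C)([C@@H](Cc1cc(OC)c(C)cc1O)OC(C)=O)[C@]12CC[C@](C)(C[C@@H](/C=C(\C)CCC=C(C)C)O1)O2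
F3 | step 19 | (2S,3R)-2-[(1R,3S,5R)-3-[(1E)-2,6-dimethylhepta-1,5-dien-1-yl]-5-methyl-2,8-dioxabicyclo[3.2.1]octan-1-yl]hex-5-yne-1,2,3-triol | OC[C@](O)([C@@H](CC#C)O)[C@]12CC[C@](C)(C[C@@H](/C=C(\C)CCC=C(C)C)O1)O2
F4 | step 15 | (4R,6S,7E)-4-hydroxy-N-methoxy-N,4,8,12-tetramethyl-6-[(triethylsilyl)oxy]trideca-7,11-dienamide | CON(C)C(=O)CC[C@@](C)(O)C[C@H](O[Si](CC)(CC)CC)/C=C(\C)CCC=C(C)C
F5 | step 15 | (4R,6S,7E)-N-methoxy-N,4,8,12-tetramethyl-6-[(triethylsilyl)oxy]-4-[(trimethylsilyl)oxy]trideca-7,11-dienamide | CON(C)C(=O)CC[C@@](C)(O[Si](C)(C)C)C[C@H](O[Si](CC)(CC)CC)/C=C(\C)CCC=C(C)C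
F6 | step 15 | bis-silylated enone (25 with the tertiary hydroxyl as its trimethylsilyl ether) | C[Si](C)(C)C#CC/C=C(/CO[Si](C)(C)C(C)(C)C)C(=O)CC[C@@](C)(O[Si](C)(C)C)C[C@H](O[Si](CC)(CC)CC)/C=C(\C)CCC=C(C)C
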